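The 28-membered ring (C1 = propyl-bearing carbon, O2, C3 = ester carbonyl, on to N27 and C28 = amide carbonyl) is cut at C18–C19. Across C18=C19 the CO2H on C19 and carbon C17 lie on the same side. Adding H and CO2H to opposite faces of an alkyne would leave exactly this, so the ring is closed as the C16=C17–C18≡C19 enyne and the acid comes later. Ring-closing alkyne metathesis makes the triple bond and the macrocycle in one operation and spares alkene, ketone, ester and amide. The precursor is an open ester–amide chain with two methyl-capped alkynes. Its C22/C23 diol travels as one acetonide and, once freed, steers tin to C19.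

Key step: step 26

Remark: atom labels C1–C28 are those of the target ring and are also used for the fragments.
Design note: the C22/C23 diol is kept as one isopropylidene ketal. The sugar then delivers it in one step, no alkoxide ever sits beside a silyl ether (no silyl migration), and the three hydroxyls freed later all lie on the C19 side of the alkyne.
Assumption: lipase AK is taken to acetylate the hydroxymethyl group beside the (S)-centre of diol 2. The two ends of 3 are interchangeable, so the opposite sense would only reverse the order in which they are elaborated.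

Step 1
Reactants: 1 cis-2,4-dimethylglutaric anhydride
Product: 2 meso-2,4-dimethylpentane-1,5-diol
Conditions: LiAlH4, THF, 0 °C to reflux; aq. NaOH work-up
Reagents that add atoms: none
Why: Hydride reduction of a cyclic anhydride to the diol touches neither methyl-bearing centre, so the cis (meso) relationship of C4 and C6 is kept.

Step 2
Reactants: 2 meso-2,4-dimethylpentane-1,5-diol
Product: 3 (2R,4S)-5-acetoxy-2,4-dimethylpentan-1-ol (acetate on the C3 oxygen; free OH on C7)
Conditions: lipase AK (Pseudomonas fluorescens), vinyl acetate, THF, rt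
Reagents that add atoms: vinyl acetate C=COC(C)=O
Why: Enzymatic desymmetrisation by irreversible transesterification should acylate only one enantiotopic hydroxymethyl group, which fixes the syn pair C4/C6 as a single enantiomer and tells the two chain ends apart.

Step 3
Reactants: 3 (2R,4S)-5-acetoxy-2,4-dimethylpentan-1-ol
Product: 4 (2S,4R)-2,4-dimethyl-5-oxopentyl acetate (C7 aldehyde)
Conditions: TEMPO (cat.), PhI(OAc)2, CH2Cl2, rt
Reagents that add atoms: none
Why: Oxoammonium (TEMPO) oxidation stops at the aldehyde under nearly neutral conditions, so the adjacent centre C6 should not epimerise and the acetate stays.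

Step 4
Reactants: 4 (2S,4R)-2,4-dimethyl-5-oxopentyl acetate; 5 (3-benzyloxypropyl)triphenylphosphonium bromide
Product: 7 (2S,4R,5Z)-8-benzyloxy-2,4-dimethyloct-5-en-1-yl acetate, via phosphonium ylide 6 (not isolated)
Conditions: 5, NaHMDS, THF, 0 °C; then 4, −78 °C to rt
Reagents that add atoms: none
Why: Wittig olefination with a preformed non-stabilised ylide adds C8–C10 at low temperature without enolising the aldehyde, and the alkene geometry does not matter because the next step saturates it.

Step 5
Reactants: 7 (2S,4R,5Z)-8-benzyloxy-2,4-dimethyloct-5-en-1-yl acetate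
Product: 8 (2S,4S)-8-hydroxy-2,4-dimethyloctyl acetate
Conditions: H2 (1 atm), Pd/C, EtOH/EtOAc, rt
Reagents that add atoms: none
Why: Heterogeneous catalytic hydrogenation saturates C7=C8 and hydrogenolyses the benzyl ether in the same operation, while the acetate and both stereocentres are inert.

Step 6
Reactants: 8 (2S,4S)-8-hydroxy-2,4-dimethyloctyl acetate
Product: 9 (2S,4S)-8-iodo-2,4-dimethyloctyl acetate
Conditions: I2, PPh3, imidazole, CH2Cl2, 0 °C to rt
Reagents that add atoms: iodine II
Why: Appel-type iodination converts the unhindered primary C10 alcohol by SN2 displacement of its alkoxyphosphonium ion under buffered conditions.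

Step 7
Reactants: 10 cyclohex-2-en-1-one
Product: 12 (R)-(3-ethylcyclohex-1-en-1-yl)oxytrimethylsilane, via ethylzinc enolate 11 (not isolated)
Conditions: Et2Zn, Cu(OTf)2 (1 mol %), phosphoramidite from (R)-binaphthol and bis[(S)-1-phenylethyl]amine (2 mol %), toluene, −30 °C; then TMSOTf, −30 °C to rt
Reagents that add atoms: diethylzinc CC[Zn]CC; trimethylsilyl triflate C[Si](C)(C)OS(=O)(=O)C(F)(F)F
Why: Copper-catalysed asymmetric conjugate addition of a dialkylzinc sets C15 (R) under ligand control, and silylation of the regiodefined zinc enolate locks the double bond between the future C11 and C16.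

Step 8
Reactants: 12 (R)-(3-ethylcyclohex-1-en-1-yl)oxytrimethylsilane
Product: 14 methyl (R)-5-ethyl-6-oxohexanoate, via aldehyde acid 13 (not isolated)
Conditions: O3, CH2Cl2/MeOH, −78 °C; Me2S, −78 °C to rt; then TMSCHN2, toluene/MeOH, 0 °C
Reagents that add atoms: ozone [O-][O+]=O; (trimethylsilyl)diazomethane C[Si](C)(C)C=[N+]=[N-]
Why: Ozonolysis of a silyl enol ether opens the ring to a C16 aldehyde and a C11 acid, and base-free diazoalkane esterification masks the acid at once, so C15 next to the aldehyde keeps its configuration.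

Step 9
Reactants: 14 methyl (R)-5-ethyl-6-oxohexanoate
Product: 15 methyl (5R,6E)-5-ethyl-7-iodohept-6-enoate
Conditions: CrCl2, CHI3, THF/1,4-dioxane, 0 °C to rt
Reagents that add atoms: iodoform IC(I)I
Why: Takai iodo-olefination with the geminal dichromium reagent should give the (E)-alkenyl iodide (C16=C17), attacks only the aldehyde, and is too weakly basic to disturb C15 or the ester.

Step 10
Reactants: 15 methyl (5R,6E)-5-ethyl-7-iodohept-6-enoate; 16 propyne
Product: 17 methyl (5R,6E)-5-ethyldec-6-en-8-ynoate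
Conditions: Pd(PPh3)4 (5 mol %), CuI (10 mol %), Et3N, THF, rt
Reagents that add atoms: none
Why: Sonogashira coupling of an alkenyl iodide with a terminal alkyne proceeds at room temperature with retention of the E geometry and installs C18 together with its methyl cap.

Step 11
Reactants: 17 methyl (5R,6E)-5-ethyldec-6-en-8-ynoate
Product: 18 S-ethyl (5R,6E)-5-ethyldec-6-en-8-ynethioate
Conditions: AlMe3, EtSH, CH2Cl2, 0 °C; then 17, 0 °C to rt
Reagents that add atoms: ethanethiol CCS
Why: Ester-to-thiol-ester exchange with a dimethylaluminium thiolate gives the acyl partner for the ketone synthesis directly, with no hydrolysis step and without touching the enyne.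

Step 12
Reactants: 9 (2S,4S)-8-iodo-2,4-dimethyloctyl acetate; 18 S-ethyl (5R,6E)-5-ethyldec-6-en-8-ynethioate
Product: 20 (2S,4S,13R,14E)-13-ethyl-2,4-dimethyl-9-oxooctadec-14-en-16-yn-1-yl acetate, via alkylzinc iodide 19 (not isolated)
Conditions: 9, Zn dust (BrCH2CH2Br, TMSCl activation), THF, 40 °C; then 18, PdCl2(PPh3)2 (5 mol %), toluene, rt
Reagents that add atoms: none
Why: In the Fukuyama ketone synthesis the thiol ester adds to zerovalent palladium and is alkylated by the mild alkylzinc iodide, so C10–C11 forms without over-addition and with acetate and enyne intact, and zinc sits on the saturated partner so that no radical formed during insertion can cyclise onto an alkene.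

Step 13
Reactants: 20 (2S,4S,13R,14E)-13-ethyl-2,4-dimethyl-9-oxooctadec-14-en-16-yn-1-yl acetate
Product: 21 (2S,4S,13R,14E)-13-ethyl-1-hydroxy-2,4-dimethyloctadec-14-en-16-yn-9-one
Conditions: K2CO3, MeOH, rt
Reagents that add atoms: none
Why: Base-catalysed transesterification removes the primary acetate, and no stereocentre in the molecule is acidic enough to suffer.

Step 14
Reactants: 21 (2S,4S,13R,14E)-13-ethyl-1-hydroxy-2,4-dimethyloctadec-14-en-16-yn-9-one
Product: 22 (2S,4S,13R,14E)-13-ethyl-2,4-dimethyl-9-oxooctadec-14-en-16-ynoic acid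
Conditions: TEMPO (cat.), PhI(OAc)2, MeCN/H2O, rt
Reagents that add atoms: water O
Why: TEMPO/PhI(OAc)2 oxidation in aqueous acetonitrile takes the primary alcohol through the aldehyde hydrate to the C3 acid under mild conditions that spare the enyne, the ketone and the C4 centre.

Step 15
Reactants: 23 L-norvaline
Product: 24 (S)-2-hydroxypentanoic acid
Conditions: NaNO2, H2SO4 (1 M aq.), 0 °C to rt
Reagents that add atoms: water O
Why: Diazotisation of an α-amino acid runs through an α-lactone (double inversion), so hydroxyl replaces nitrogen with net retention and C1 is (S).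

Step 16
Reactants: 25 2-deoxy-D-ribose
Product: 26 3,4-O-isopropylidene-2-deoxy-D-erythro-pentopyranose (anomer mixture)
Conditions: 2-methoxypropene, PPTS (cat.), DMF, 0 °C
Reagents that add atoms: 2-methoxypropene C=C(C)OC
Why: Kinetic acetalisation engages the cis 3,4-diol of the pyranose form, so the sugar supplies C23 (S) and C22 (R) under one ketal while the lactol remains a masked C25 aldehyde.

Step 17
Reactants: 26 3,4-O-isopropylidene-2-deoxy-D-erythro-pentopyranose
Product: 27 [(4R,5S)-5-allyl-2,2-dimethyl-1,3-dioxolan-4-yl]methanol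
Conditions: MePPh3Br, KOtBu, THF, 0 °C; then 26, 0 °C to rt
Reagents that add atoms: methyltriphenylphosphonium bromide C[P+](c1ccccc1)(c1ccccc1)c1ccccc1.[Br-]
Why: Wittig methylenation of the open-chain aldehyde tautomer of the lactol adds C26 and at the same time frees the primary C21 hydroxyl.

Step 18
Reactants: 27 [(4R,5S)-5-allyl-2,2-dimethyl-1,3-dioxolan-4-yl]methanol
Product: 28 [(4R,5S)-5-allyl-2,2-dimethyl-1,3-dioxolan-4-yl]methyl trifluoromethanesulfonate
Conditions: Tf2O, 2,6-lutidine, CH2Cl2, −78 °C; used at once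
Reagents that add atoms: triflic anhydride O=S(=O)(OS(=O)(=O)C(F)(F)F)C(F)(F)F
Why: Sulfonylation with Tf2O and a hindered pyridine base turns the β-branched primary alcohol into a leaving group reactive enough for displacement at −78 °C.

Step 19
Reactants: 28 [(4R,5S)-5-allyl-2,2-dimethyl-1,3-dioxolan-4-yl]methyl trifluoromethanesulfonate; 16 propyne
Product: 31 (4S,5R)-4-allyl-2,2-dimethyl-5-(pent-3-yn-1-yl)-1,3-dioxolane, via 1,3-dilithiopropyne 29 (not isolated), via lithium acetylide 30 (not isolated)
Conditions: 16, n-BuLi (2 equiv), TMEDA, Et2O/hexane, −78 °C to rt; 28, THF, −78 °C; then MeI, DMPU, −78 °C to rt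
Reagents that add atoms: iodomethane CI
Why: In this propargylation of an alkyl electrophile with 1,3-dilithiopropyne the more reactive propargylic carbon displaces the triflate (SN2, C20–C21 bond) and the surviving acetylide is then methylated, giving the capped alkyne in one flask without touching C22.

Step 20
Reactants: 31 (4S,5R)-4-allyl-2,2-dimethyl-5-(pent-3-yn-1-yl)-1,3-dioxolane
Product: 32 (4S,5R)-2,2-dimethyl-4-(oxiran-2-ylmethyl)-5-(pent-3-yn-1-yl)-1,3-dioxolane (both C25 epimers)
Conditions: mCPBA, NaHCO3, CH2Cl2, 0 °C to rt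
Reagents that add atoms: 3-chloroperoxybenzoic acid OOC(=O)c1cccc(Cl)c1
Why: Prilezhaev epoxidation picks the alkene over the far less nucleophilic internal alkyne, and since no facial control is expected both C25 epimers should form.

Step 21
Reactants: 32 (4S,5R)-2,2-dimethyl-4-(oxiran-2-ylmethyl)-5-(pent-3-yn-1-yl)-1,3-dioxolane (both C25 epimers)
Product: 33 (4S,5R)-2,2-dimethyl-4-{[(2S)-oxiran-2-yl]methyl}-5-(pent-3-yn-1-yl)-1,3-dioxolane
Conditions: (S,S)-Co(salen)(OAc) [salen = N,N'-bis(3,5-di-tert-butylsalicylidene)cyclohexane-1,2-diaminate] (1 mol %), H2O (0.55 equiv), THF, 0 °C to rt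
Reagents that add atoms: none
Why: In the hydrolytic kinetic resolution the (S,S)-cobalt salen catalyst should hydrolyse the (25R)-epoxide much faster, so catalyst control leaves the (25S)-epoxide and the polar diol is removed by chromatography.

Step 22
Reactants: 33 (4S,5R)-2,2-dimethyl-4-{[(2S)-oxiran-2-yl]methyl}-5-(pent-3-yn-1-yl)-1,3-dioxolane
Product: 34 (2S)-1-azido-3-[(4S,5R)-2,2-dimethyl-5-(pent-3-yn-1-yl)-1,3-dioxolan-4-yl]propan-2-ol
Conditions: NaN3, NH4Cl, MeOH/H2O, 65 °C
Reagents that add atoms: sodium azide [Na+].[N-]=[N+]=[N-]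
Why: SN2 opening of a terminal epoxide by azide takes place at the unhindered C26, so the C25–O bond and its (S) configuration are untouched.

Step 23
Reactants: 34 (2S)-1-azido-3-[(4S,5R)-2,2-dimethyl-5-(pent-3-yn-1-yl)-1,3-dioxolan-4-yl]propan-2-ol
Product: 35 TBS ether of 34 (C25 OTBS; C26 azide)
Conditions: TBSCl, imidazole, DMF, rt
Reagents that add atoms: tert-butyldimethylsilyl chloride CC(C)(C)[Si](C)(C)Cl
Why: Imidazole-promoted silylation of the only free hydroxyl is routine and leaves azide, ketal and alkyne alone.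

Step 24
Reactants: 35 TBS ether of 34; 24 (S)-2-hydroxypentanoic acid
Product: 37 (2S)-N-{(2S)-2-(tert-butyldimethylsilyloxy)-3-[(4S,5R)-2,2-dimethyl-5-(pent-3-yn-1-yl)-1,3-dioxolan-4-yl]propyl}-2-hydroxypentanamide, via primary amine 36 (not isolated)
Conditions: PPh3, THF/H2O, 50 °C; concentrate; then 24, EDC·HCl, HOBt, iPr2NEt, CH2Cl2, 0 °C to rt
Reagents that add atoms: none
Why: Staudinger reduction is specific for the azide beside the alkyne, and in the carbodiimide/HOBt amide coupling the amine outruns the hydroxyl by far, so the α-hydroxy acid needs no protection and, lacking an oxazolone pathway, keeps C1 (S).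

Step 25
Reactants: 37 hydroxy amide (C19–C28 and C1 part); 22 (2S,4S,13R,14E)-13-ethyl-2,4-dimethyl-9-oxooctadec-14-en-16-ynoic acid
Product: 38 seco enyne-yne (O2–C3 ester and N27–C28 amide in place; methyl-capped alkynes at C18 and C19; C22/C23 acetonide; C25 OTBS)
Conditions: MNBA (2-methyl-6-nitrobenzoic anhydride), DMAP, Et3N, CH2Cl2, rt
Reagents that add atoms: none
Why: Shiina esterification (mixed anhydride, acyl transfer by DMAP) acylates the hindered C1 hydroxyl with retention because the C1–O bond is never broken.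

Step 26
Reactants: 38 seco enyne-yne
Product: 39 28-membered cycloenyne (C18≡C19; 16E; C22/C23 acetonide; C25 OTBS)
Conditions: Mo(≡CC6H4-4-OMe)(OSiPh3)3 (10–15 mol %), 5 Å molecular sieves, toluene (1 mM), rt to 60 °C
Reagents that add atoms: none
Why: The alkylidyne first swaps onto one methyl-capped alkyne through a molybdacyclobutadiene ([2+2] cycloaddition, then cycloreversion), and the substrate-bound alkylidyne then engages the other alkyne terminus in the same way, releasing but-2-yne. This is ring-closing alkyne metathesis to a macrocyclic 1,3-enyne, an established use of triarylsilanolate molybdenum alkylidynes. The single ring formed, the 28-membered macrocycle, is closed end to end by joining C18 to C19; it is unstrained, so high dilution and uptake of but-2-yne by the sieves decide between cyclisation and oligomerisation. No stereocentre is created, and the E geometry of C16=C17 is not touched. The step needs chemoselectivity for C≡C over C=C, ketone, ester, ketal, silyl ether and secondary amide; the silanolate ligands secure it by tempering the Lewis acidity of molybdenum, and every hydroxyl in 38 is masked.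

Step 27
Reactants: 39 28-membered cycloenyne
Product: 40 cycloenyne triol (free OH on C22, C23 and C25)
Conditions: HCl (1 M aq.), THF/MeOH, rt
Reagents that add atoms: none
Why: Acid hydrolysis cleaves the cis-dioxolane and the silyl ether together to free the steering hydroxyls, while ester, amide, ketone and enyne are stable to dilute acid at room temperature.

Step 28
Reactants: 40 cycloenyne triol
Product: 41 (16E,18Z)-19-tributylstannyl diene triol (Sn on C19 cis to C17; H on C18)
Conditions: [Cp*RuCl]4 (5 mol %), Bu3SnH (slow addition), CH2Cl2, rt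
Reagents that add atoms: tributyltin hydride CCCC[SnH](CCCC)CCCC
Why: In the ruthenium-catalysed trans-hydrostannation a hydrogen bond from the C22 hydroxyl (reinforced by its C23 neighbour) to the chloride on ruthenium should orient the bound alkyne so that tin goes to the nearer C19 and hydrogen reaches C18 from the opposite face, and since all three hydroxyls lie on the C19 side none can steer the other way.

Step 29
Reactants: 41 (16E,18Z)-19-tributylstannyl diene triol
Product: 42 (16E,18Z)-19-iodo diene triol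
Conditions: I2, CH2Cl2, −78 to 0 °C
Reagents that add atoms: iodine II
Why: Iododestannylation is an ipso electrophilic substitution with retention of alkene geometry and is far faster at low temperature than any reaction of iodine with the diene or the hydroxyls.

Step 30
Reactants: 42 (16E,18Z)-19-iodo diene triol
Product: 43 tris-TES ether of 42 (C22, C23 and C25 OTES)
Conditions: TESCl, imidazole, DMAP (cat.), DMF, 0 °C to rt
Reagents that add atoms: chlorotriethylsilane CC[Si](Cl)(CC)CC
Why: Silylation blocks the C22 hydroxyl, which would otherwise trap the acylpalladium species of the next step as a six-membered lactone, and TESCl/imidazole does not enolise the C11 ketone.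

Step 31
Reactants: 43 tris-TES ether of 42
Product: 44 2-(trimethylsilyl)ethyl ester of the tris-TES-protected target
Conditions: Pd(PPh3)4 (10 mol %), CO (1 atm), Me3SiCH2CH2OH, Et3N, DMF, 60 °C
Reagents that add atoms: carbon monoxide [C-]#[O+]; 2-(trimethylsilyl)ethanol C[Si](C)(C)CCO
Why: Palladium-catalysed alkoxycarbonylation of an alkenyl iodide (oxidative addition, CO insertion, alcoholysis) keeps the alkene geometry, so the ester carbon ends up on C19 cis to C17.

Step 32
Reactants: 44 2-(trimethylsilyl)ethyl ester of the tris-TES-protected target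
Product: 45 CNP0182412.1
Conditions: TBAF, AcOH, THF, 0 °C to rt; pH 5 buffer work-up
Reagents that add atoms: none
Why: Fluoride cleaves the three TES ethers and fragments the 2-(trimethylsilyl)ethyl ester with loss of ethene, while the acetic acid buffer keeps the medium too mild for epimerisation at C1 or C4, acyl migration, or lactonisation onto the C22 hydroxyl.

Compound list
1 | cis-2,4-dimethylglutaric anhydride (meso) | C[C@H]1C[C@@H](C)C(=O)OC1=O | starting material
2 | meso-2,4-dimethylpentane-1,5-diol | OC[C@@H](C)C[C@@H](C)CO | intermediate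
3 | (2R,4S)-5-acetoxy-2,4-dimethylpentan-1-ol | CC(=O)OC[C@@H](C)C[C@@H](C)CO | intermediate
4 | (2S,4R)-2,4-dimethyl-5-oxopentyl acetate | CC(=O)OC[C@@H](C)C[C@@H](C)C=O | intermediate
5 | (3-benzyloxypropyl)triphenylphosphonium bromide | [Br-].c1ccccc1COCCC[P+](c1ccccc1)(c1ccccc1)c1ccccc1 | starting material
6 | (3-benzyloxypropylidene)triphenylphosphorane | c1ccccc1COCCC=P(c1ccccc1)(c1ccccc1)c1ccccc1 | intermediate
7 | (2S,4R,5Z)-8-benzyloxy-2,4-dimethyloct-5-en-1-yl acetate | CC(=O)OC[C@@H](C)C[C@@H](C)/C=C\CCOCc1ccccc1 | intermediate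
8 | (2S,4S)-8-hydroxy-2,4-dimethyloctyl acetate | CC(=O)OC[C@@H](C)C[C@@H](C)CCCCO | intermediate
9 | (2S,4S)-8-iodo-2,4-dimethyloctyl acetate | CC(=O)OC[C@@H](C)C[C@@H](C)CCCCI | intermediate
10 | cyclohex-2-en-1-one | O=C1C=CCCC1 | starting material
11 | ethylzinc (R)-3-ethylcyclohex-1-en-1-olate | CC[Zn]OC1=C[C@H](CC)CCC1 | intermediate
12 | (R)-(3-ethylcyclohex-1-en-1-yl)oxytrimethylsilane | C[Si](C)(C)OC1=C[C@H](CC)CCC1 | intermediate
13 | (R)-5-ethyl-6-oxohexanoic acid | OC(=O)CCC[C@@H](CC)C=O | intermediate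
14 | methyl (R)-5-ethyl-6-oxohexanoate | COC(=O)CCC[C@@H](CC)C=O | intermediate
15 | methyl (5R,6E)-5-ethyl-7-iodohept-6-enoate | COC(=O)CCC[C@@H](CC)/C=C/I | intermediate
16 | propyne | CC#C | starting material
17 | methyl (5R,6E)-5-ethyldec-6-en-8-ynoate | COC(=O)CCC[C@@H](CC)/C=C/C#CC | intermediate
18 | S-ethyl (5R,6E)-5-ethyldec-6-en-8-ynethioate | CCSC(=O)CCC[C@@H](CC)/C=C/C#CC | intermediate
19 | [(5S,7S)-8-acetoxy-5,7-dimethyloctyl]zinc iodide | CC(=O)OC[C@@H](C)C[C@@H](C)CCCC[Zn]I | intermediate
20 | (2S,4S,13R,14E)-13-ethyl-2,4-dimethyl-9-oxooctadec-14-en-16-yn-1-yl acetate | CC(=O)OC[C@@H](C)C[C@@H](C)CCCCC(=O)CCC[C@@H](CC)/C=C/C#CC | intermediate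
21 | (2S,4S,13R,14E)-13-ethyl-1-hydroxy-2,4-dimethyloctadec-14-en-16-yn-9-one | OC[C@@H](C)C[C@@H](C)CCCCC(=O)CCC[C@@H](CC)/C=C/C#CC | intermediate
22 | (2S,4S,13R,14E)-13-ethyl-2,4-dimethyl-9-oxooctadec-14-en-16-ynoic acid | OC(=O)[C@@H](C)C[C@@H](C)CCCCC(=O)CCC[C@@H](CC)/C=C/C#CC | intermediate
23 | L-norvaline | CCC[C@H](N)C(=O)O | starting material
24 | (S)-2-hydroxypentanoic acid | CCC[C@H](O)C(=O)O | intermediate
25 | 2-deoxy-D-ribose | O=CC[C@H](O)[C@H](O)CO | starting material
26 | 3,4-O-isopropylidene-2-deoxy-D-erythro-pentopyranose | OC1C[C@@H]2OC(C)(C)O[C@@H]2CO1 | intermediate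
27 | [(4R,5S)-5-allyl-2,2-dimethyl-1,3-dioxolan-4-yl]methanol | C=CC[C@@H]1OC(C)(C)O[C@@H]1CO | intermediate
28 | [(4R,5S)-5-allyl-2,2-dimethyl-1,3-dioxolan-4-yl]methyl trifluoromethanesulfonate | C=CC[C@@H]1OC(C)(C)O[C@@H]1COS(=O)(=O)C(F)(F)F | intermediate
29 | 1,3-dilithiopropyne | [Li]CC#C[Li] | intermediate
30 | lithium acetylide of (4S,5R)-4-allyl-5-(but-3-yn-1-yl)-2,2-dimethyl-1,3-dioxolane | C=CC[C@@H]1OC(C)(C)O[C@@H]1CCC#C[Li] | intermediate
31 | (4S,5R)-4-allyl-2,2-dimethyl-5-(pent-3-yn-1-yl)-1,3-dioxolane | C=CC[C@@H]1OC(C)(C)O[C@@H]1CCC#CC | intermediate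
32 | (4S,5R)-2,2-dimethyl-4-(oxiran-2-ylmethyl)-5-(pent-3-yn-1-yl)-1,3-dioxolane, both C25 epimers | C1OC1C[C@@H]2OC(C)(C)O[C@@H]2CCC#CC | intermediate
33 | (4S,5R)-2,2-dimethyl-4-{[(2S)-oxiran-2-yl]methyl}-5-(pent-3-yn-1-yl)-1,3-dioxolane | C1O[C@H]1C[C@@H]2OC(C)(C)O[C@@H]2CCC#CC | intermediate
34 | (2S)-1-azido-3-[(4S,5R)-2,2-dimethyl-5-(pent-3-yn-1-yl)-1,3-dioxolan-4-yl]propan-2-ol | [N-]=[N+]=NC[C@@H](O)C[C@@H]1OC(C)(C)O[C@@H]1CCC#CC | intermediate
35 | TBS ether of 34 | [N-]=[N+]=NC[C@@H](O[Si](C)(C)C(C)(C)C)C[C@@H]1OC(C)(C)O[C@@H]1CCC#CC | intermediate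
36 | (2S)-2-(tert-butyldimethylsilyloxy)-3-[(4S,5R)-2,2-dimethyl-5-(pent-3-yn-1-yl)-1,3-dioxolan-4-yl]propan-1-amine | NC[C@@H](O[Si](C)(C)C(C)(C)C)C[C@@H]1OC(C)(C)O[C@@H]1CCC#CC | intermediate
37 | hydroxy amide from 36 and 24 (1S,22R,23S,25S) | CCC[C@H](O)C(=O)NC[C@@H](O[Si](C)(C)C(C)(C)C)C[C@@H]1OC(C)(C)O[C@@H]1CCC#CC | intermediate
38 | seco enyne-yne (C22/C23 acetonide, C25 OTBS) | CC#CCC[C@H]1OC(C)(C)O[C@H]1C[C@H](O[Si](C)(C)C(C)(C)C)CNC(=O)[C@H](CCC)OC(=O)[C@@H](C)C[C@@H](C)CCCCC(=O)CCC[C@@H](CC)/C=C/C#CC | intermediate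
39 | 28-membered cycloenyne (C22/C23 acetonide, C25 OTBS) | CCC[C@@H]1OC(=O)[C@@H](C)C[C@@H](C)CCCCC(=O)CCC[C@@H](CC)/C=C/C#CCC[C@H]2OC(C)(C)O[C@H]2C[C@H](O[Si](C)(C)C(C)(C)C)CNC1=O | intermediate
40 | cycloenyne triol | CCC[C@@H]1OC(=O)[C@@H](C)C[C@@H](C)CCCCC(=O)CCC[C@@H](CC)/C=C/C#CCC[C@@H](O)[C@@H](O)C[C@H](O)CNC1=O | intermediate
41 | (16E,18Z)-19-tributylstannyl diene triol | CCC[C@@H]1OC(=O)[C@@H](C)C[C@@H](C)CCCCC(=O)CCC[C@@H](CC)/C=C/C=C(\[Sn](CCCC)(CCCC)CCCC)CC[C@@H](O)[C@@H](O)C[C@H](O)CNC1=O | intermediate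
42 | (16E,18Z)-19-iodo diene triol | CCC[C@@H]1OC(=O)[C@@H](C)C[C@@H](C)CCCCC(=O)CCC[C@@H](CC)/C=C/C=C(\I)CC[C@@H](O)[C@@H](O)C[C@H](O)CNC1=O | intermediate
43 | tris-TES ether of 42 | CCC[C@@H]1OC(=O)[C@@H](C)C[C@@H](C)CCCCC(=O)CCC[C@@H](CC)/C=C/C=C(\I)CC[C@@H](O[Si](CC)(CC)CC)[C@@H](O[Si](CC)(CC)CC)C[C@H](O[Si](CC)(CC)CC)CNC1=O | intermediate
44 | 2-(trimethylsilyl)ethyl ester of the tris-TES-protected target | CCC[C@@H]1OC(=O)[C@@H](C)C[C@@H](C)CCCCC(=O)CCC[C@@H](CC)/C=C/C=C(\C(=O)OCC[Si](C)(C)C)CC[C@@H](O[Si](CC)(CC)CC)[C@@H](O[Si](CC)(CC)CC)C[C@H](O[Si](CC)(CC)CC)CNC1=O | intermediate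
45 | CNP0182412.1 (1S,4S,6S,15R,16E,18Z,22R,23S,25S) | CCC[C@@H]1OC(=O)[C@@H](C)C[C@@H](C)CCCCC(=O)CCC[C@@H](CC)/C=C/C=C(\C(=O)O)CC[C@@H](O)[C@@H](O)C[C@H](O)CNC1=O | target

Total step count: 32.
Longest linear sequence: 17 steps (25 to 45 through steps 16–32). The line from 1 through steps 1–6, 12–14 and 25–32 is equally long.

Steps most likely to fail

1. Step 28.
What may go wrong: a hydrogen bond from a hydroxyl three carbons away may orient the catalyst too weakly, so that tin is delivered partly to C18. Conjugation with C16=C17 may add a bias of its own.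
Fallback, from 40 back to 42: the hydrogen bond is replaced by a covalent tether. Triol 40 is silylated with 1,1,3,3-tetramethyldisilazane to the tris(dimethylsilyl) ether F1. [RuCl2(C6H6)]2 then catalyses an intramolecular anti-hydrosilylation. The Si–H on O22 can reach C19 only through a six-membered exo-dig transition state, which gives the alkylidene oxasilinane F2 with silicon on C19 cis to C17. Iododesilylation with NIS in hexafluoroisopropanol (retention), followed by mild aqueous acid to hydrolyse the remaining Si–O bonds, returns iodide 42.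

2. Step 26.
What may go wrong: intermolecular metathesis may outrun ring closure and lead to oligomerisation, or turnover may become too slow at the dilution that cyclisation needs.
Fallback, from 37 and 20 back to 39: C18≡C19 is made between two molecules at normal concentration, and the ring is closed at the O2–C3 ester instead. Alcohol 37 is acetylated (Ac2O, pyridine) to the C1 acetate F3. Alkyne cross-metathesis of F3 with an excess of 20 under the same molybdenum alkylidyne gives the open-chain enyne diacetate F4. K2CO3 in MeOH removes both acetates to give the diol F5. TEMPO/PhI(OAc)2 in aqueous MeCN oxidises only the primary C3 alcohol to give the seco hydroxy acid F6. MNBA/DMAP macrolactonisation under slow addition closes the 28-membered ring to 39.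

3. Step 19.
What may go wrong: the dianion may act as a base toward the triflate (elimination), it may react through its allenyl form, or methylation of the acetylide may stay incomplete.
Fallback, from 28 back to 31: a monoanion with a blocked alkyne end is used and the cap is exchanged afterwards. Lithiated 1-(trimethylsilyl)propyne (n-BuLi, THF, −78 °C) displaces the triflate to give the silyl alkyne F7. K2CO3 in MeOH gives the terminal alkyne F8. n-BuLi followed by MeI returns 31.

Further compounds
F1 | step 28 | tris(dimethylsilyl) ether of triol 40 | CCC[C@@H]1OC(=O)[C@@H](C)C[C@@H](C)CCCCC(=O)CCC[C@@H](CC)/C=C/C#CCC[C@@H](O[SiH](C)C)[C@@H](O[SiH](C)C)C[C@H](O[SiH](C)C)CNC1=O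
F2 | step 28 | alkylidene oxasilinane (O22–SiMe2–C19 ring, 18Z; O23 and O25 as dimethylsilyl ethers) | CCC[C@@H]1OC(=O)[C@@H](C)C[C@@H](C)CCCCC(=O)CCC[C@@H](CC)/C=C/C=C(\[Si]2(C)C)CC[C@@H](O2)[C@@H](O[SiH](C)C)C[C@H](O[SiH](C)C)CNC1=O
F3 | step 26 | C1 acetate of hydroxy amide 37 | CCC[C@H](OC(C)=O)C(=O)NC[C@@H](O[Si](C)(C)C(C)(C)C)C[C@@H]1OC(C)(C)O[C@@H]1CCC#CC
F4 | step 26 | open-chain enyne diacetate (C18≡C19 in place; acetates on the C3 and C1 oxygens) | CC(=O)OC[C@@H](C)C[C@@H](C)CCCCC(=O)CCC[C@@H](CC)/C=C/C#CCC[C@H]1OC(C)(C)O[C@H]1C[C@H](O[Si](C)(C)C(C)(C)C)CNC(=O)[C@H](CCC)OC(C)=O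
F5 | step 26 | open-chain enyne diol | OC[C@@H](C)C[C@@H](C)CCCCC(=O)CCC[C@@H](CC)/C=C/C#CCC[C@H]1OC(C)(C)O[C@H]1C[C@H](O[Si](C)(C)C(C)(C)C)CNC(=O)[C@H](CCC)O
F6 | step 26 | seco hydroxy acid | OC(=O)[C@@H](C)C[C@@H](C)CCCCC(=O)CCC[C@@H](CC)/C=C/C#CCC[C@H]1OC(C)(C)O[C@H]1C[C@H](O[Si](C)(C)C(C)(C)C)CNC(=O)[C@H](CCC)O
F7 | step 19 | (4S,5R)-4-allyl-2,2-dimethyl-5-[4-(trimethylsilyl)but-3-yn-1-yl]-1,3-dioxolane | C=CC[C@@H]1OC(C)(C)O[C@@H]1CCC#C[Si](C)(C)C
F8 | step 19 | (4S,5R)-4-allyl-5-(but-3-yn-1-yl)-2,2-dimethyl-1,3-dioxolane | C=CC[C@@H]1OC(C)(C)O[C@@H]1CCC#C
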